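**Plan**

- Retrosynthesis: first the eight benzyl ethers and all silicon are removed, then the interflavan bond C4(upper)–C8(lower) is cut, then the lower C4–O bond and the two bonds (C8–Si, Si–O3) of a one-atom SiMe2 bridge.
- Forward: both pyran rings come intact from the two enantiomers of epicatechin. The lower unit is hydroxylated at C4, brominated at C8, lithiated and clipped through SiMe2 to the upper 3-OH; an oxidant then joins the units within that bridge.
- Enabling feature: upper C4 is a CH2 benzylic to an A ring oxygenated at C5, C7 and C8a, so hydride loss gives a stabilised cation. The upper 3-oxygen is vicinal and cis to the bond to be made. Lower C8 lies between the O-bearing C7 and C8a and para to the O-bearing C5, so ipso attack there gives a triply oxygen-stabilised, β-silyl arenium ion.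
- Stereochemistry: C2/C3 of both units come from the chiral pool. Lower C4 is set by anti capture of a C4 cation by water (trans to the axial 3-OH). Upper C4 is set by delivery of the aryl group from the 3-O–Si tether (cis to O3, all-cis upper ring).
- Helpers: the SiMe2 bridge, two TBS groups and eight benzyl ethers, removed in steps 7 and 8.

Key step: step 7

Remark: (+)-epicatechin (2S,3S) and (−)-epicatechin (2R,3R) are both taken as commercial; "cis/trans" refer to substituents on the pyran ring, and the target is read as upper unit (2S,3S,4R, all-cis) and lower unit (2R,3R,4S, 2,3-cis-3,4-trans).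

**Route**

Step 1
Reactants: 1 (+)-epicatechin; 2 benzyl bromide
Product: 3 5,7,3',4'-tetra-O-benzyl-(+)-epicatechin
Conditions: BnBr (4.4 equiv), K2CO3, DMF, 0 °C → rt
Reagents that add atoms: benzyl bromide, BrCc1ccccc1
Why: Williamson etherification of the four phenoxides, which are far more acidic than the secondary 3-OH, should leave the 3-OH free and C2/C3 untouched.

Step 2
Reactants: 4 (−)-epicatechin; 2 benzyl bromide
Product: 5 5,7,3',4'-tetra-O-benzyl-(−)-epicatechin
Conditions: BnBr (4.4 equiv), K2CO3, DMF, 0 °C → rt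
Reagents that add atoms: benzyl bromide, BrCc1ccccc1
Why: the same Williamson etherification as in step 1, on the enantiomeric monomer.

Step 3
Reactants: 5 5,7,3',4'-tetra-O-benzyl-(−)-epicatechin; 6 water
Product: 7 (2R,3R,4S)-5,7,3',4'-tetra-O-benzylflavan-3,4-diol (4-OH trans to 3-OH)
Conditions: DDQ (1.5 equiv), CH2Cl2/H2O (20:1), rt
Reagents that add atoms: water, O
Why: DDQ benzylic C–H oxidation (hydride abstraction at C4, cation stabilised by O5, O7 and O1) followed by capture by water anti to the axial 3-OH should give the 4-OH trans to the 3-OH (4S), and a second oxidation is disfavoured because the remaining C4–H is pseudo-equatorial.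

Step 4
Reactants: 7 the 3,4-diol; 8 tert-butyldimethylsilyl chloride
Product: 9 3,4-bis-O-TBS ether of 7
Conditions: TBSCl (3 equiv), imidazole, DMAP (cat.), DMF, 40 °C
Reagents that add atoms: tert-butyldimethylsilyl chloride, CC(C)(C)[Si](C)(C)Cl
Why: Corey silylation under non-Lewis-acidic conditions should protect both secondary alcohols without ionising the benzylic C4–O bond, so its configuration is kept.

Step 5
Reactants: 9 the bis-TBS ether; 10 N-bromosuccinimide
Product: 11 8-bromo derivative of 9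
Conditions: NBS (1.05 equiv), CH2Cl2, −78 → 0 °C
Reagents that add atoms: N-bromosuccinimide, O=C1CCC(=O)N1Br
Why: electrophilic aromatic bromination should go to C8, the more nucleophilic and less hindered of the two free A-ring positions (C6 lies between two benzyloxy groups), as is known for benzylated flavan-3-ols.

Step 6
Reactants: 11 the 8-bromide; 12 dichlorodimethylsilane; 3 5,7,3',4'-tetra-O-benzyl-(+)-epicatechin
Product: 15 silicon-tethered precursor (3-O-[dimethyl(lower-unit-8-yl)silyl] ether of 3), via 8-lithio arene 13 (not isolated), via 8-chlorodimethylsilyl arene 14 (not isolated)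
Conditions: t-BuLi (2.0 equiv), THF, −78 °C; cannulated into Me2SiCl2 (5 equiv), −78 °C → rt; volatiles removed; then 3 (0.9 equiv), imidazole, DMAP (cat.), CH2Cl2, 0 °C → rt; Et3N-deactivated silica
Reagents that add atoms: dichlorodimethylsilane, C[Si](C)(Cl)Cl
Why: bromine–lithium exchange is faster than attack on benzyl or silyl ethers at −78 °C, inverse addition to excess Me2SiCl2 should silylate the aryllithium once, and the chlorosilane then silylates the free axial 3-OH of 3 (silyl ether formation) without touching any stereocentre.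

Step 7
Reactants: 15 the silicon-tethered precursor
Product: 18 octa-O-benzyl dimer triol (upper 3-OH; lower 3,4-diol; target configuration), via C4 cation ion pair 16 (not isolated), via O3-silylated coupled dimer 17 (not isolated)
Conditions: DDQ (1.05 equiv), 2,6-di-tert-butyl-4-methylpyridine, LiClO4, 4 Å MS, CH2Cl2, −40 → 0 °C; then TBAF/AcOH (1:1), THF, 0 °C → rt
Reagents that add atoms: none
Why: Proposed new method: DDQ should abstract the pseudo-axial hydride of the upper C4 methylene (the lower C4–H is pseudo-equatorial and α to a bulky silyloxy group, hence shut off) to give a C4 cation stabilised by O5, O7 and O1 and paired with DDQH−; the silicon-bound lower C8, held over the O3 face by the C3–O–Si link, then attacks ipso through a five-membered 1-oxa-2-sila spiro transition state (5-exo-trig at both the cation and the arene), and the arenium ion, stabilised by O7, O1, O5 and the β C–Si bond, rearomatises by passing silicon to the DDQH− phenoxide. The closest known reaction types are the intramolecular delivery of aryl groups from 2-O-aryldimethylsilyl tethers to glycosyl oxocarbenium ions (1,2-cis C-aryl glycosides), ipso-desilylative SEAr of aryl silanes, and the DDQ-mediated C4–H functionalisation of benzylated flavan-3-ols used in step 3. No ring is kept, since the spiro ring is transient and fluoride then removes the silicon bridge and both TBS groups in the same flask. The only new stereocentre, upper C4, is controlled by the tether: C8 can reach C4 only on the face of O3, which should place the new aryl group cis to the 3-oxygen and the 2-aryl group (all-cis), the opposite of intermolecular attack. The step needs site selectivity (C8 and not C6, fixed by the C–Si bond), selectivity between the two C4 positions (see above; 1.05 equiv of DDQ also limits oxidation of the product methine), and a 1:1 union without oligomers (secured by the tether, by the lower C4 oxygen being a non-ionising TBS ether, and by base-buffered, non-acidic conditions that also suppress protodesilylation).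

Step 8
Reactants: 18 the octa-O-benzyl dimer triol
Product: 19 target (CNP0114173.1)
Conditions: H2 (1 atm), Pd(OH)2/C, THF/H2O, rt; filtration under Ar, lyophilisation
Reagents that add atoms: none
Why: neutral hydrogenolysis of the eight primary benzyl aryl ethers should be much faster than cleavage of the hindered secondary C4–O bond, and water as cosolvent makes any solvolysis of the 4-OH degenerate, so all stereocentres should be kept.

**Compound list**

1 | (+)-epicatechin, (2S,3S) | Oc1cc(O)c2c(c1)O[C@@H](c1ccc(O)c(O)c1)[C@@H](O)C2 | starting material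
2 | benzyl bromide | BrCc1ccccc1 | starting material
3 | 5,7,3',4'-tetra-O-benzyl-(+)-epicatechin | O(Cc1ccccc1)c1cc(OCc2ccccc2)c2c(c1)O[C@@H](c1ccc(OCc3ccccc3)c(OCc3ccccc3)c1)[C@@H](O)C2 | intermediate
4 | (−)-epicatechin, (2R,3R) | Oc1cc(O)c2c(c1)O[C@H](c1ccc(O)c(O)c1)[C@H](O)C2 | starting material
5 | 5,7,3',4'-tetra-O-benzyl-(−)-epicatechin | O(Cc1ccccc1)c1cc(OCc2ccccc2)c2c(c1)O[C@H](c1ccc(OCc3ccccc3)c(OCc3ccccc3)c1)[C@H](O)C2 | intermediate
6 | water | O | starting material
7 | (2R,3R,4S)-5,7,3',4'-tetra-O-benzylflavan-3,4-diol | O(Cc1ccccc1)c1cc(OCc2ccccc2)c2c(c1)O[C@H](c1ccc(OCc3ccccc3)c(OCc3ccccc3)c1)[C@H](O)[C@H]2O | intermediate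
8 | tert-butyldimethylsilyl chloride | CC(C)(C)[Si](C)(C)Cl | starting material
9 | 3,4-bis-O-TBS ether of 7 | O(Cc1ccccc1)c1cc(OCc2ccccc2)c2c(c1)O[C@H](c1ccc(OCc3ccccc3)c(OCc3ccccc3)c1)[C@H](O[Si](C)(C)C(C)(C)C)[C@H]2O[Si](C)(C)C(C)(C)C | intermediate
10 | N-bromosuccinimide | O=C1CCC(=O)N1Br | starting material
11 | 8-bromo derivative of 9 | O(Cc1ccccc1)c1cc(OCc2ccccc2)c2c(c1Br)O[C@H](c1ccc(OCc3ccccc3)c(OCc3ccccc3)c1)[C@H](O[Si](C)(C)C(C)(C)C)[C@H]2O[Si](C)(C)C(C)(C)C | intermediate
12 | dichlorodimethylsilane | C[Si](C)(Cl)Cl | starting material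
13 | 8-lithio arene from 11 | O(Cc1ccccc1)c1cc(OCc2ccccc2)c2c(c1[Li])O[C@H](c1ccc(OCc3ccccc3)c(OCc3ccccc3)c1)[C@H](O[Si](C)(C)C(C)(C)C)[C@H]2O[Si](C)(C)C(C)(C)C | intermediate
14 | 8-(chlorodimethylsilyl) arene | O(Cc1ccccc1)c1cc(OCc2ccccc2)c2c(c1[Si](C)(C)Cl)O[C@H](c1ccc(OCc3ccccc3)c(OCc3ccccc3)c1)[C@H](O[Si](C)(C)C(C)(C)C)[C@H]2O[Si](C)(C)C(C)(C)C | intermediate
15 | silicon-tethered precursor (upper O3–SiMe2–C8 lower) | O(Cc1ccccc1)c1cc(OCc2ccccc2)c2c(c1)O[C@@H](c1ccc(OCc3ccccc3)c(OCc3ccccc3)c1)[C@@H](O[Si](C)(C)c1c(OCc3ccccc3)cc(OCc3ccccc3)c4c1O[C@H](c1ccc(OCc3ccccc3)c(OCc3ccccc3)c1)[C@H](O[Si](C)(C)C(C)(C)C)[C@H]4O[Si](C)(C)C(C)(C)C)C2 | intermediate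
16 | upper C4 cation of 15, ion pair with DDQH− | O(Cc1ccccc1)c1cc(OCc2ccccc2)c2c(c1)O[C@@H](c1ccc(OCc3ccccc3)c(OCc3ccccc3)c1)[C@@H](O[Si](C)(C)c1c(OCc3ccccc3)cc(OCc3ccccc3)c4c1O[C@H](c1ccc(OCc3ccccc3)c(OCc3ccccc3)c1)[C@H](O[Si](C)(C)C(C)(C)C)[C@H]4O[Si](C)(C)C(C)(C)C)[CH+]2.[O-]c1c(Cl)c(Cl)c(O)c(C#N)c1C#N | intermediate
17 | coupled dimer, upper O3 carrying SiMe2–O-aryl(DDQH), lower bis-TBS | O(Cc1ccccc1)c1cc(OCc2ccccc2)c2c(c1)O[C@@H](c1ccc(OCc3ccccc3)c(OCc3ccccc3)c1)[C@@H](O[Si](C)(C)Oc1c(Cl)c(Cl)c(O)c(C#N)c1C#N)[C@H]2c1c(OCc2ccccc2)cc(OCc2ccccc2)c2c1O[C@H](c1ccc(OCc3ccccc3)c(OCc3ccccc3)c1)[C@H](O[Si](C)(C)C(C)(C)C)[C@H]2O[Si](C)(C)C(C)(C)C | intermediate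
18 | octa-O-benzyl dimer triol | O(Cc1ccccc1)c1cc(OCc2ccccc2)c2c(c1)O[C@@H](c1ccc(OCc3ccccc3)c(OCc3ccccc3)c1)[C@@H](O)[C@H]2c1c(OCc2ccccc2)cc(OCc2ccccc2)c2c1O[C@H](c1ccc(OCc3ccccc3)c(OCc3ccccc3)c1)[C@H](O)[C@H]2O | intermediate
19 | CNP0114173.1 | Oc1cc(O)c2c(c1)O[C@@H](c1ccc(O)c(O)c1)[C@@H](O)[C@H]2c1c(O)cc(O)c2c1O[C@H](c1ccc(O)c(O)c1)[C@H](O)[C@H]2O | target

**Step count and risks**

Total steps: 8. Longest linear sequence: 7 (steps 2–8, from (−)-epicatechin).

Steps most likely to fail:

1. Step 7. The oxidant may attack the electron-rich silyl-arene by electron transfer instead of abstracting the C4 hydride. The cation may lose H3 to a flav-3-ene before the crowded ipso attack occurs. The aryl–silicon bond may be protonolysed by the hydroquinone, or the product methine may be oxidised further. The fallback uses the known ketone addition/ionic reduction sequence, established for the enantiomeric all-cis dimer; it sets out from 3 and 11 and comes back at 18. Compound 3 is silylated (TBSCl, imidazole, DMF) to the 3-O-TBS ether F1. DDQ in wet CH2Cl2 gives the 4-hydroxy compound F2 (OH trans to the 3-OTBS), and Dess–Martin periodinane gives the 4-ketone F3. The aryllithium 13, made from 11 with t-BuLi at −78 °C, adds to F3 anti to the axial 3-OTBS to give the tertiary carbinol F4. Bu3SnH/TFA in CH2Cl2 at low temperature ionises the tertiary, doubly benzylic carbinol faster than the secondary C4–OTBS of the lower unit and delivers hydride anti to the 3-OTBS and 2-aryl groups, which leaves the aryl group cis to O3 in the tris-TBS all-cis dimer F5. TBAF then gives 18.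

2. Step 6. The hindered, di-ortho-substituted aryllithium may be protonated or arylate silicon twice. The chlorosilane may hydrolyse, silylation of the axial 3-OH may stall, or the tether may be cleaved on silica. The fallback changes the Si–O bond formation; it sets out from 11 and comes back at 15. The aryllithium 13 is quenched with chlorodimethylsilane to the chromatographically stable aryl(dimethyl)hydrosilane F6. F6 is then joined to 3 by rhodium(II) perfluorobutyrate-catalysed dehydrogenative alcoholysis of the Si–H bond (CH2Cl2, rt), which releases hydrogen and gives 15 without a chlorosilane.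

3. Step 8. The benzylic C4–O bond of the lower unit may be hydrogenolysed. Once the 5- and 7-phenols are free, the 4-OH may ionise to a quinone methide and lead to self-condensation, and the catechols may oxidise in air. The fallback changes the order of deprotection; it sets out from 15 and comes back at 19. The DDQ stage of step 7 is run as before but worked up with K2CO3/MeOH in place of fluoride, which removes only the labile silicon bridge and gives the bis-TBS dimer F7 (upper 3-OH free, lower 3,4-bis-OTBS). Hydrogenolysis (H2, Pd(OH)2/C, THF/H2O) with the C4 oxygen still masked as a hindered, non-ionising silyl ether gives the bis-TBS octaphenol F8. Buffered fluoride (TBAF/AcOH, THF, under Ar; Sephadex LH-20) then gives 19.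

**Further compounds**

F1 | step 7 | 3-O-TBS ether of 3 | O(Cc1ccccc1)c1cc(OCc2ccccc2)c2c(c1)O[C@@H](c1ccc(OCc3ccccc3)c(OCc3ccccc3)c1)[C@@H](O[Si](C)(C)C(C)(C)C)C2
F2 | step 7 | 4-hydroxy derivative of F1 (OH trans to 3-OTBS) | O(Cc1ccccc1)c1cc(OCc2ccccc2)c2c(c1)O[C@@H](c1ccc(OCc3ccccc3)c(OCc3ccccc3)c1)[C@@H](O[Si](C)(C)C(C)(C)C)[C@@H]2O
F3 | step 7 | 4-ketone of the upper unit, 3-O-TBS | O(Cc1ccccc1)c1cc(OCc2ccccc2)c2c(c1)O[C@@H](c1ccc(OCc3ccccc3)c(OCc3ccccc3)c1)[C@@H](O[Si](C)(C)C(C)(C)C)C2=O
F4 | step 7 | tertiary C4 carbinol dimer, tris-TBS | O(Cc1ccccc1)c1cc(OCc2ccccc2)c2c(c1)O[C@@H](c1ccc(OCc3ccccc3)c(OCc3ccccc3)c1)[C@@H](O[Si](C)(C)C(C)(C)C)[C@]2(O)c1c(OCc2ccccc2)cc(OCc2ccccc2)c2c1O[C@H](c1ccc(OCc3ccccc3)c(OCc3ccccc3)c1)[C@H](O[Si](C)(C)C(C)(C)C)[C@H]2O[Si](C)(C)C(C)(C)C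
F5 | step 7 | all-cis octa-O-benzyl dimer, tris-TBS | O(Cc1ccccc1)c1cc(OCc2ccccc2)c2c(c1)O[C@@H](c1ccc(OCc3ccccc3)c(OCc3ccccc3)c1)[C@@H](O[Si](C)(C)C(C)(C)C)[C@H]2c1c(OCc2ccccc2)cc(OCc2ccccc2)c2c1O[C@H](c1ccc(OCc3ccccc3)c(OCc3ccccc3)c1)[C@H](O[Si](C)(C)C(C)(C)C)[C@H]2O[Si](C)(C)C(C)(C)C
F6 | step 6 | 8-(dimethylsilyl) arene of the lower unit | O(Cc1ccccc1)c1cc(OCc2ccccc2)c2c(c1[SiH](C)C)O[C@H](c1ccc(OCc3ccccc3)c(OCc3ccccc3)c1)[C@H](O[Si](C)(C)C(C)(C)C)[C@H]2O[Si](C)(C)C(C)(C)C
F7 | step 8 | octa-O-benzyl dimer, lower 3,4-bis-OTBS, upper 3-OH | O(Cc1ccccc1)c1cc(OCc2ccccc2)c2c(c1)O[C@@H](c1ccc(OCc3ccccc3)c(OCc3ccccc3)c1)[C@@H](O)[C@H]2c1c(OCc2ccccc2)cc(OCc2ccccc2)c2c1O[C@H](c1ccc(OCc3ccccc3)c(OCc3ccccc3)c1)[C@H](O[Si](C)(C)C(C)(C)C)[C@H]2O[Si](C)(C)C(C)(C)C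
F8 | step 8 | free octaphenol dimer, lower 3,4-bis-OTBS | Oc1cc(O)c2c(c1)O[C@@H](c1ccc(O)c(O)c1)[C@@H](O)[C@H]2c1c(O)cc(O)c2c1O[C@H](c1ccc(O)c(O)c1)[C@H](O[Si](C)(C)C(C)(C)C)[C@H]2O[Si](C)(C)C(C)(C)C
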